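## Structural features

Diplotrin A (12) is a 3-methoxyflavone in which benzene ring A is fused to the γ-pyrone ring C (a 4H-chromen-4-one) and benzene ring B is attached through the C2–C1' bond. Ring A carries methoxy groups at C7 and C8, ring C a methoxy group at C3, and ring B a methoxy group at C4' with free hydroxyls at C2' and C5'. The molecule has no stereocentre, so the problem is regiochemical: six oxygens must be told apart, four as methyl ethers that stay and two as phenols that end free. The 2',5'-dihydroxy pair is a para-hydroquinone that oxidises easily to the quinone in air and base. The 2'-hydroxyl is ortho to C2, so in an open-chain 1,3-dicarbonyl precursor it could close a pyrone ring in the wrong direction. The C3 enol ether and the aryl methyl ethers exclude hard Lewis acids at the end. The feature used is that C2 is a single carbon at the carbonyl oxidation level between C1' of ring B and C3, while C3 with its methoxy group is the α-carbon of the C4 ketone on ring A, so that C2 can be carbon monoxide placed between a ring-B aryl iodide and the enolisable methoxyacetyl ketone of ring A.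

## Logic of the disconnections

12 is traced back to 11 by cutting the O2'–CH2Ph and O5'–CH2Ph bonds. The hydroquinone is the most fragile part of 12, so it is released last and every earlier intermediate is an air-stable ether. The forward step must be neutral and must leave the C2=C3 bond and all methyl ethers alone.

11 is traced back to 10 by cutting O1–C2, with C2 returning to a carbonyl. This opens ring C to an acyclic 1,3-dicarbonyl chain that already holds every carbon and oxygen. The forward dehydration is only unambiguous if the ring-A hydroxyl is the one free phenol, so the ring-B oxygens stay benzylated, and the acid must be mild enough for those ethers.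

10 is traced back to 4, 7 and 8 by cutting C1'–C2 and C2–C3. This divides the molecule into a ring-A half, a ring-B half and a one-carbon unit, with the C3 methoxy group already in 4. The forward step has to form both bonds at one carbon and end as the C-acyl product, whichever nucleophilic site of 4 is acylated first; 9 is the O-acyl stage on that path.

4 is traced back to 1 and 2 by cutting the aryl–carbonyl bond (future C4a–C4) and restoring the methyl group on the future O1; 3 is the stage before that methyl group is lost. Both pieces are commercial, so the whole ring-A half costs one step. The forward acylation must go ortho to a terminal methoxy group of 1, and the demethylation must be confined to the ether chelated to the new ketone.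

7 is traced back to 6 by cutting the C1'–I bond. The iodine serves only as the handle for the palladium step, and without it the ring-B half is a simple protected arene. The forward iodination must go para to the methoxy group, the position where the activating effects of two alkoxy groups coincide.

6 is traced back to 5 by cutting the two O–benzyl bonds. 5 is commercial and already has the 1,2,4-oxygen pattern of ring B with the correct oxygen methylated, so no oxygen has to be introduced or differentiated later. The forward alkylation must avoid oxidation of the hydroquinone.

## Other disconnections considered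

Alternative 1: The cut runs through ring B at C5'–C6', C1'–C2' and C2'–C3', so that ring B is built on a finished chromone.
- Forward step: 2-ethynyl-3,7,8-trimethoxy-4H-chromen-4-one A1 would be heated with the zerovalent chromium carbene complex (CO)5Cr=C(OMe)C(OMe)=CH2 A2 in a Dötz benzannulation. Insertion of the alkyne of A1 into the Cr=C bond of A2, insertion of a CO ligand to a vinylketene, six-electron ring closure and tautomerisation would give 2-(2-hydroxy-4,5-dimethoxyphenyl)-3,7,8-trimethoxy-4H-chromen-4-one A3.
- In favour: a whole ring and three C–C bonds form in one step. A terminal alkyne places its large substituent next to the CO-derived carbon, so the 2'-hydroxyl would appear free and already distinguished without a protecting group. In complexity gained per step this is better than the chosen key step, which closes no ring.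
- Against: the carbene carbon carries its alkoxy group into C5', so A3 is the 5'-O-methyl ether of 12 and not 12. Removing one methyl group out of five is not defensible, so a carbene with a cleavable O-substituent and an extra deprotection would be needed. A1 needs a complete ring C with the C3 methoxy group and a C2 alkynylation, which is already longer than the whole chosen route. A2 must be made separately from Cr(CO)6 and is used stoichiometrically. A conjugated, electron-poor alkyne such as A1 is a less dependable benzannulation partner.
- Comparison: both plans use CO as a one-carbon building block, and in that idea they are equal. There it comes from a stoichiometric metal and becomes C2'; here it is gas under catalytic palladium and becomes C2. On structure the chosen plan delivers the correct oxygen pattern, and on step count it is much shorter.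

Alternative 2: The cut is C4a–C4, C4–C3 and O1–C2, so ring C is assembled from 6-iodo-2,3-dimethoxyphenol A4, 1,4-bis(benzyloxy)-2-ethynyl-5-methoxybenzene A5 and CO.
- Forward step: zerovalent palladium formed from PdCl2(PPh3)2 would insert into the C–I bond of A4, take up CO and couple with the terminal alkyne A5 to an ynone. The phenol would then add in the 6-endo sense to give 2-[2,5-bis(benzyloxy)-4-methoxyphenyl]-7,8-dimethoxy-4H-chromen-4-one A6.
- In favour: ring C closes in the coupling step itself and three bonds form at once. This is better than the chosen key step, which needs step 5 for ring closure. A5 would come from 7 by alkynylation and desilylation, so the ring-B chemistry is shared.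
- Against: C3 enters as the terminal alkyne carbon and therefore carries hydrogen, so A6 lacks the C3 methoxy group. It would have to be added later by C3 oxidation and O-methylation, next to a hindered ortho-benzyloxyaryl group. 5-exo closure to the aurone skeleton competes with the 6-endo mode. The iodination leading to A4 must distinguish ortho from para to the hydroxyl.
- Comparison: both are three-component palladium carbonylations with CO as a ring-C carbon (C4 there, C2 here), so mechanism and practical hazards are equal. On structure the chosen plan is better because the C3 oxygen is present from the start. On step count the alternative should need about nine steps against six.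

Alternative 3: The cut is the C4–C4a bond.
- Forward step: (E)-3-[2,5-bis(benzyloxy)-4-methoxyphenyl]-3-(2,3-dimethoxyphenoxy)-2-methoxyprop-2-enoic acid A7 would be converted with (COCl)2 into the acid chloride A8, that is (E)-3-[2,5-bis(benzyloxy)-4-methoxyphenyl]-3-(2,3-dimethoxyphenoxy)-2-methoxyprop-2-enoyl chloride A8. SnCl4 would then activate A8 for intramolecular Friedel–Crafts acylation of the dimethoxyphenoxy ring at its only free position ortho to the ether oxygen. This would close ring C and give 2-[2,5-bis(benzyloxy)-4-methoxyphenyl]-3,7,8-trimethoxy-4H-chromen-4-one A9, which is the same compound as 11.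
- In favour: ring closure and the C4 carbonyl arrive in one step, and the site of attack on ring A is unambiguous. A9 needs only the hydrogenolysis of step 6, so the endgame is equal to the chosen plan. No CO gas and no palladium are needed, which is a practical advantage.
- Against: A7 is a tetrasubstituted push–pull alkene that must have the carboxyl group cis to the aryloxy group, and its preparation would take several steps with uncertain geometry. SnCl4 and the HCl set free when A8 is made threaten the benzyl ethers, especially the chelating 2'-ether, and the enol ether. Ring B is more electron-rich than ring A, and Lewis-acid-promoted isomerisation of the alkene of A8 would let the acylium ion reach C6' and form an indenone.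
- Comparison: on structure both plans pass through the same chromone. On mechanism the chosen plan forms its C–C bonds under base with a catalytic metal, whereas the alternative exposes the most sensitive groups to a stoichiometric Lewis acid. On step count the chosen plan is shorter because both of its fragments take one or two steps.

Key step: step 4

Remark on the chemistry: locants (O1, C2, C3, C4, C4a, primed ring-B positions) follow the flavone numbering of 12 throughout. Compound 10 is drawn as the diketo form although it should exist largely as a chelated enol; its C2 centre is labile, is handled as the racemate and disappears in step 5. The structures of 4, 7 and 10 map atom by atom onto 12.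

## Route

Step 1
Reactants: 1 1,2,3-trimethoxybenzene; 2 methoxyacetyl chloride
Product: 4 1-(2-hydroxy-3,4-dimethoxyphenyl)-2-methoxyethan-1-one, via 2,3,4-trimethoxyphenyl methoxymethyl ketone 3 (not isolated)
Conditions: AlCl3 (2.5 equiv), CH2Cl2, 0 °C → reflux; then ice, aq. HCl
Reagents that add atoms: none
Why: Friedel–Crafts acylation of 1 should occur at C4 (para to the C1 methoxy group, ortho to the C3 methoxy group) to give 3. AlCl3 held between the ketone oxygen and the ortho methoxy oxygen in a six-membered chelate then cleaves only that methyl ether, and work-up gives the hydrogen-bonded ortho-hydroxy ketone.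

Step 2
Reactants: 5 2-methoxyhydroquinone (2-methoxybenzene-1,4-diol)
Product: 6 1,4-bis(benzyloxy)-2-methoxybenzene
Conditions: BnBr (2.3 equiv), K2CO3 (3 equiv), DMF, 60 °C, N2
Reagents that add atoms: benzyl bromide, BrCc1ccccc1
Why: Double Williamson etherification of the two phenols. The mixture is degassed because the hydroquinone anion is easily oxidised to the quinone.

Step 3
Reactants: 6 1,4-bis(benzyloxy)-2-methoxybenzene
Product: 7 1,4-bis(benzyloxy)-2-iodo-5-methoxybenzene
Conditions: NIS (1.05 equiv), TFA (10 mol %), MeCN, 0 °C → rt, dark
Reagents that add atoms: N-iodosuccinimide, O=C1CCC(=O)N1I
Why: Electrophilic aromatic iodination with acid-activated NIS. C5 of 6 is para to the methoxy group and ortho to the C4 benzyloxy group, the usual site of substitution in 1,2,4-trialkoxybenzenes, whereas C3 is crowded between two alkoxy groups and C6 is activated by only one.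

Step 4
Reactants: 4 1-(2-hydroxy-3,4-dimethoxyphenyl)-2-methoxyethan-1-one; 7 1,4-bis(benzyloxy)-2-iodo-5-methoxybenzene; 8 carbon monoxide
Product: 10 1-[2,5-bis(benzyloxy)-4-methoxyphenyl]-3-(2-hydroxy-3,4-dimethoxyphenyl)-2-methoxypropane-1,3-dione (racemic at C2), via ring-A aryl 2,5-bis(benzyloxy)-4-methoxybenzoate 9 (not isolated)
Conditions: Pd(OAc)2 (5 mol %), Ph2P(CH2)4PPh2 (dppb, 6 mol %), DBU (3 equiv), CO (5 bar), DMSO, 90 °C; then aq. NH4Cl; 4 in slight excess (1.2 equiv)
Reagents that add atoms: none
Why: Pd(OAc)2 is reduced in the flask to zerovalent palladium held by the bisphosphine, which inserts into the C1'–I bond of 7; 8 then coordinates and inserts to give the aroyl–palladium iodide. Under DBU the ring-A phenoxide of 4 should take up the aroyl group first to give ester 9, whose α-methoxy ketone is enolised by the same base so that the aroyl group migrates from oxygen to carbon (Baker–Venkataraman acyl transfer through a six-membered transition state); any enolate acylated directly on carbon gives the same product, so C1'–C2 and C2–C3 form in either course. The closest known reaction type is the palladium-catalysed carbonylative coupling of aryl halides with ketones and with 2-hydroxyaryl ketones, which leads to 1,3-diketones and, at higher temperature, to flavones. No ring is closed. The one new sp3 centre, C2 of the propanedione, lies between two carbonyl groups, forms as a racemate, is labile through the enol and is erased in step 5, so nothing has to control it. The selectivity needed is chemoselectivity between carbon, enol-oxygen and phenoxide acylation, and the substrate secures it: every O-acyl product is a reactive ester that can pass the acyl group on, while the C-acyl product leaves the equilibrium as a chelated, doubly stabilised enolate. The benzyl ethers keep the ring-B oxygens out of the reaction, the iodide allows 90 °C (below the range in which base closes ring C, so that 10 can be isolated), and CO pressure on the electron-rich aryl–palladium species favours insertion over reduction of the iodide.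

Step 5
Reactants: 10 1-[2,5-bis(benzyloxy)-4-methoxyphenyl]-3-(2-hydroxy-3,4-dimethoxyphenyl)-2-methoxypropane-1,3-dione
Product: 11 2-[2,5-bis(benzyloxy)-4-methoxyphenyl]-3,7,8-trimethoxy-4H-chromen-4-one
Conditions: TsOH·H2O (10 mol %), toluene, 90 °C
Reagents that add atoms: none
Why: Acid-catalysed cyclodehydration of a 1-(2-hydroxyaryl)-1,3-diketone. The ring-A hydroxyl is the only free phenol, so its 6-exo-trig addition to the ring-B carbonyl and loss of water can only form O1–C2, and aromatisation to the γ-pyrone drives the reaction and removes the labile C2 centre of 10. Catalytic sulfonic acid in toluene should leave the aryl benzyl and methyl ethers intact.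

Step 6
Reactants: 11 2-[2,5-bis(benzyloxy)-4-methoxyphenyl]-3,7,8-trimethoxy-4H-chromen-4-one
Product: 12 diplotrin A, 2-(2,5-dihydroxy-4-methoxyphenyl)-3,7,8-trimethoxy-4H-chromen-4-one
Conditions: H2 (1 atm), Pd/C (10 wt % Pd), EtOAc/MeOH, rt; filtration and concentration under N2
Reagents that add atoms: none
Why: Catalytic hydrogenolysis of the two aryl benzyl ethers. The C2=C3 bond of the aromatic pyrone and the aryl methyl ethers should not be reduced at room temperature and 1 atm, and neutral, oxygen-free work-up protects the 2',5'-hydroquinone from oxidation to the quinone.

## Compound list

1 | 1,2,3-trimethoxybenzene | COc1cccc(OC)c1OC | starting material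
2 | methoxyacetyl chloride | COCC(=O)Cl | starting material
3 | 2-methoxy-1-(2,3,4-trimethoxyphenyl)ethan-1-one | COCC(=O)c1ccc(OC)c(OC)c1OC | intermediate
4 | 1-(2-hydroxy-3,4-dimethoxyphenyl)-2-methoxyethan-1-one | COCC(=O)c1ccc(OC)c(OC)c1O | intermediate
5 | 2-methoxyhydroquinone (2-methoxybenzene-1,4-diol) | COc1cc(O)ccc1O | starting material
6 | 1,4-bis(benzyloxy)-2-methoxybenzene | COc1cc(OCc2ccccc2)ccc1OCc1ccccc1 | intermediate
7 | 1,4-bis(benzyloxy)-2-iodo-5-methoxybenzene | COc1cc(OCc2ccccc2)c(I)cc1OCc1ccccc1 | intermediate
8 | carbon monoxide | [C-]#[O+] | starting material
9 | 6-(2-methoxyacetyl)-2,3-dimethoxyphenyl 2,5-bis(benzyloxy)-4-methoxybenzoate | COCC(=O)c1ccc(OC)c(OC)c1OC(=O)c1cc(OCc2ccccc2)c(OC)cc1OCc1ccccc1 | intermediate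
10 | 1-[2,5-bis(benzyloxy)-4-methoxyphenyl]-3-(2-hydroxy-3,4-dimethoxyphenyl)-2-methoxypropane-1,3-dione (racemic, enolisable C2) | COc1cc(OCc2ccccc2)c(C(=O)C(OC)C(=O)c2ccc(OC)c(OC)c2O)cc1OCc1ccccc1 | intermediate
11 | 2-[2,5-bis(benzyloxy)-4-methoxyphenyl]-3,7,8-trimethoxy-4H-chromen-4-one | COc1cc(OCc2ccccc2)c(-c2oc3c(OC)c(OC)ccc3c(=O)c2OC)cc1OCc1ccccc1 | intermediate
12 | diplotrin A, 2-(2,5-dihydroxy-4-methoxyphenyl)-3,7,8-trimethoxy-4H-chromen-4-one | COc1cc(O)c(-c2oc3c(OC)c(OC)ccc3c(=O)c2OC)cc1O | target

## Step count and least certain steps

Total step count: 6. Longest linear sequence: 5 steps (5 → 6 → 7 → 10 → 11 → 12, steps 2 to 6). The ring-A branch is 4 steps (1 → 4 → 10 → 11 → 12).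

Step 4 (key step). The most likely failure is that the acyl group reaches oxygen but is not passed on to carbon, because DBU is a weak base for enolising the α-methoxy ketone. Interception of the aroyl–palladium intermediate by adventitious water, or a second aroylation of the free phenol of 10, would also leave C2–C3 formation incomplete. The fallback sets out from 7 and 4 and returns to the route at 10, passing through 9 as an isolated compound. Iodine–magnesium exchange on 7 with i-PrMgCl·LiCl (THF, 0 °C) would give [2,5-bis(benzyloxy)-4-methoxyphenyl]magnesium chloride F1. CO2 and then aq. HCl would give 2,5-bis(benzyloxy)-4-methoxybenzoic acid F2. Steglich esterification of F2 with the phenol of 4 (EDC·HCl, DMAP, CH2Cl2) would give ester 9. A classical Baker–Venkataraman rearrangement with KOt-Bu in THF (0 °C → rt, aq. HCl quench) would then deliver 10. In this variant C2 comes from CO2 and the C–C bond is made with a stoichiometric strong base.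

Step 1. The most likely failure is fragmentation of the methoxyacetylium ion with loss of CO, after which the methoxymethyl cation alkylates the arene. Over-reaction of AlCl3 with the C3 aryl methyl ether or the aliphatic methyl ether is the second risk. The fallback sets out from 1, passes through 3 as an isolated compound and returns at 4. Directed ortho-lithiation of 1 (n-BuLi, TMEDA, THF, 0 °C) would give (2,3,4-trimethoxyphenyl)lithium F3. Acylation with the Weinreb amide N,2-dimethoxy-N-methylacetamide (−78 → 0 °C, aq. HCl quench) would give 3. Chelation-controlled cleavage of the methyl ether ortho to the carbonyl with BCl3 (CH2Cl2, −78 → 0 °C) would give 4. No acylium ion is involved.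

Step 3. The most likely failure is one-electron oxidation of the very electron-rich ring by the iodonium source, leading to oxidative loss of benzyl groups towards the quinone or to biaryl coupling. Acid-promoted reversibility of C–I bond formation could also erode positional purity. The fallback sets out from 6 and returns at 7. Bromination with NBS in MeCN at 0 °C without acid would give 1,4-bis(benzyloxy)-2-bromo-5-methoxybenzene F4. Copper-catalysed aromatic halogen exchange (CuI, NaI, trans-N,N'-dimethylcyclohexane-1,2-diamine, dioxane, 110 °C) would then give 7.

Step 5. The most likely failure is acid-induced loss of the 2'-benzyl group before ring closure, which would free a second phenol and allow closure in the opposite direction. Retro-Claisen cleavage of the hindered 2-methoxy-1,3-diketone by water is the second risk. The fallback sets out from 4, 7 and 8 and returns at 11. The carbonylation of step 4 would be run at 120 °C with the same Pd(OAc)2/bisphosphine/DBU system in DMSO, so that 9 and 10 are passed through without isolation. Ring C would close under base by phenoxide addition to the ring-B carbonyl and elimination of hydroxide from the hemiketal through the C3 enolate, as in the known one-pot carbonylative flavone synthesis from 2-hydroxyaryl ketones. No acid touches the benzyl ethers and no compound outside the list is involved.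

## Further compounds

F1 | step 4 | [2,5-bis(benzyloxy)-4-methoxyphenyl]magnesium chloride | COc1cc(OCc2ccccc2)c([Mg]Cl)cc1OCc1ccccc1
F2 | step 4 | 2,5-bis(benzyloxy)-4-methoxybenzoic acid | COc1cc(OCc2ccccc2)c(C(=O)O)cc1OCc1ccccc1
F3 | step 1 | (2,3,4-trimethoxyphenyl)lithium | [Li]c1ccc(OC)c(OC)c1OC
F4 | step 3 | 1,4-bis(benzyloxy)-2-bromo-5-methoxybenzene | COc1cc(OCc2ccccc2)c(Br)cc1OCc1ccccc1
F0 | step 5 | none | none
A1 | alternative 1 | 2-ethynyl-3,7,8-trimethoxy-4H-chromen-4-one | C#Cc1oc2c(OC)c(OC)ccc2c(=O)c1OC
A2 | alternative 1 | pentacarbonyl[methoxy(1-methoxyethenyl)methylidene]chromium, (CO)5Cr=C(OMe)C(OMe)=CH2 | C=C(OC)C(OC)=[Cr](=C=O)(=C=O)(=C=O)(=C=O)=C=O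
A3 | alternative 1 | 2-(2-hydroxy-4,5-dimethoxyphenyl)-3,7,8-trimethoxy-4H-chromen-4-one | COc1cc(O)c(-c2oc3c(OC)c(OC)ccc3c(=O)c2OC)cc1OC
A4 | alternative 2 | 6-iodo-2,3-dimethoxyphenol | COc1ccc(I)c(O)c1OC
A5 | alternative 2 | 1,4-bis(benzyloxy)-2-ethynyl-5-methoxybenzene | C#Cc1cc(OCc2ccccc2)c(OC)cc1OCc1ccccc1
A6 | alternative 2 | 2-[2,5-bis(benzyloxy)-4-methoxyphenyl]-7,8-dimethoxy-4H-chromen-4-one | O=c1cc(-c2cc(OCc3ccccc3)c(OC)cc2OCc2ccccc2)oc2c(OC)c(OC)ccc12
A7 | alternative 3 | (E)-3-[2,5-bis(benzyloxy)-4-methoxyphenyl]-3-(2,3-dimethoxyphenoxy)-2-methoxyprop-2-enoic acid | CO/C(C(=O)O)=C(/Oc1cccc(OC)c1OC)c1cc(OCc2ccccc2)c(OC)cc1OCc1ccccc1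
A8 | alternative 3 | (E)-3-[2,5-bis(benzyloxy)-4-methoxyphenyl]-3-(2,3-dimethoxyphenoxy)-2-methoxyprop-2-enoyl chloride | CO/C(C(=O)Cl)=C(/Oc1cccc(OC)c1OC)c1cc(OCc2ccccc2)c(OC)cc1OCc1ccccc1
A9 | alternative 3 | 2-[2,5-bis(benzyloxy)-4-methoxyphenyl]-3,7,8-trimethoxy-4H-chromen-4-one | COc1cc(OCc2ccccc2)c(-c2oc3c(OC)c(OC)ccc3c(=O)c2OC)cc1OCc1ccccc1
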